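**Plan**

1. Numbering used throughout (target): C1 = CH(COPh), C2 = the ketone next to it, C3 = O‑bearing quaternary carbon, C4 = furandione ketone, C5 = its quaternary neighbour, C6 = CH2, C7 = CH(prenyl), C8 = C(Me)(homoprenyl), C9 = lactone C=O, O1 = lactone oxygen.
2. Retrosynthesis: cut C4–C5 (transannular Lacey–Dieckmann; furandione ring and eight‑membered carbocycle fall together) and C1–COPh. This leaves the nine‑membered lactone ring O1–C9–C5–C6–C7–C8–C1–C2–C3, in which ketone C2 is δ,ε to a C5=C6 enoate, the retron of an oxy‑Cope rearrangement.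
3. Cut C7–C8 and C2–C3 together: the ring contracts to a γ‑lactone carbinol (O1–C9–C5–C2–C3) with alkenyl groups on C2 and C5, which opens by retro‑aldol to an acyclic α‑acyloxy ester. The event is possible because C3 is both the α‑carbon of the C4 ester and joined through O1–C9 to C5.
4. Forward order: hydroxy ester plus acylketene → β‑keto ester → Knoevenagel and deconjugative prenylation (quaternary C5) → transient γ‑lactone → nine‑membered lactone (C2–C3 and C7–C8) → conjugate reduction and C1 benzoylation → furandione and eight‑membered ring last. No protecting groups are used.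
5. Stereochemistry: the glycidate‑derived C3 centre only makes the C5 epimers separable and is erased in step 6. C5 (R) comes from catalyst‑controlled prenylation and is relayed through a chair [3,3] shift with two E alkenes to C7 and C8, while the aldol face sets C3. The bridgehead C5 of the target is fixed by ring fusion and C1 by equilibration.

Key step: step 6

Assumption: C1–H of the target lies between two ketones and epimerises through the enol; the 1R configuration is taken to be the thermodynamically preferred one.
Assumption: the [3,3] shift of step 6 is taken to run through the chair array of the aldolate whose two alkenyl groups are trans on the lactone ring; the stereochemical design (5R, 6E, 2E) follows from that model.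
Assumption: geranic acid is used as its pure 2E isomer, and the catalyst antipode in step 5 is the one that favours the 5R epimer (both pseudo‑enantiomeric catalysts are sold).

**Step 1**
Reactants: 1 methyl (2S)-oxirane-2-carboxylate; 2 (2-methylprop-1-en-1-yl)magnesium bromide
Product: 3 methyl (2S)-2-hydroxy-5-methylhex-4-enoate
Conditions: CuI (10 mol %), THF, −40 °C; 1 M HCl work-up
Reagents that add atoms: 2 (2-methylprop-1-en-1-yl)magnesium bromide, CC(C)=C[Mg]Br
Why: Copper-catalysed SN2 opening of the epoxide by the alkenylmagnesium reagent occurs at the unsubstituted carbon, so the stereocentre (later C3) is carried unchanged into the α-hydroxy ester.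

**Step 2**
Reactants: 4 (2E)-geranic acid; 5 2,2-dimethyl-1,3-dioxane-4,6-dione
Product: 6 5-[(2E)-1-hydroxy-3,7-dimethylocta-2,6-dien-1-ylidene]-2,2-dimethyl-1,3-dioxane-4,6-dione
Conditions: N,N'-dicyclohexylcarbodiimide, 4-(dimethylamino)pyridine, CH2Cl2, 0 → 25 °C
Reagents that add atoms: 5 2,2-dimethyl-1,3-dioxane-4,6-dione, CC1(C)OC(=O)CC(=O)O1
Why: C-acylation of the cyclic malonate with the carbodiimide-activated acid should give the enolised acyl derivative without touching the 2E double bond.

**Step 3**
Reactants: 6 acyl dioxanedione; 3 methyl (2S)-2-hydroxy-5-methylhex-4-enoate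
Product: 8 methyl (2S)-2-{[(4E)-5,9-dimethyl-3-oxodeca-4,8-dienoyl]oxy}-5-methylhex-4-enoate, via acylketene 7 (not isolated)
Conditions: toluene, 85 °C
Reagents that add atoms: 3 methyl (2S)-2-hydroxy-5-methylhex-4-enoate, COC(=O)[C@@H](O)CC=C(C)C
Why: Thermal loss of acetone and CO2 gives acylketene 7, which the secondary alcohol traps as the β-keto ester (acylketene esterification) under neutral conditions that leave the stereocentre and both alkenes untouched.

**Step 4**
Reactants: 8 β-keto ester; 9 5-methylhex-4-enal
Product: 10 methyl (2S)-2-{[(4E)-5,9-dimethyl-2-(5-methylhex-4-en-1-ylidene)-3-oxodeca-4,8-dienoyl]oxy}-5-methylhex-4-enoate (E/Z mixture at the new C5=C6 bond)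
Conditions: piperidine (10 mol %), AcOH (10 mol %), 4 Å molecular sieves, CH2Cl2, 0 → 25 °C
Reagents that add atoms: 9 5-methylhex-4-enal, CC(C)=CCCC=O
Why: Knoevenagel condensation at the doubly activated C5 methylene (between the C9 ester and the C2 ketone) gives the alkylidene β-keto ester; its E/Z ratio is irrelevant because step 5 passes through the common extended enolate.

**Step 5**
Reactants: 10 alkylidene β-keto ester; 11 1-bromo-3-methylbut-2-ene
Product: 12 methyl (2S)-2-{[(2R,4E)-5,9-dimethyl-2-(3-methylbut-2-en-1-yl)-2-[(1E)-5-methylhexa-1,4-dien-1-yl]-3-oxodeca-4,8-dienoyl]oxy}-5-methylhex-4-enoate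
Conditions: Cs2CO3 (solid), O-allyl-N-(9-anthracenylmethyl)cinchoninium or -cinchonidinium bromide (10 mol %, pseudo-enantiomer giving the 5R epimer), toluene, −20 °C; chromatography
Reagents that add atoms: 11 1-bromo-3-methylbut-2-ene, CC(C)=CCBr
Why: Deconjugative α-alkylation of a Knoevenagel adduct under asymmetric phase-transfer catalysis: γ-deprotonation at C7 gives the extended enolate, C-alkylation at C5 creates the quaternary centre (5R, catalyst control) and the E C6=C7 bond, and the minor 5S epimer, a diastereomer because of the resident C3 centre, is removed by chromatography.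

**Step 6**
Reactants: 12 acyclic α-acyloxy ester
Product: 16 methyl (2S,5S,6S,7E)-5-methyl-2,6,8-tris(3-methylbut-2-en-1-yl)-5-(4-methylpent-3-en-1-yl)-3,9-dioxo-2,3,4,5,6,9-hexahydrooxonine-2-carboxylate, via potassium ester enolate 13 (not isolated), via potassium aldolate 14 (not isolated), via potassium enolate 15 (not isolated)
Conditions: KN(SiMe3)2 (1.05 equiv), 18-crown-6 (1.1 equiv), THF, −78 → −20 °C; AcOH, −78 °C
Reagents that add atoms: none
Why: Proposed new method: deprotonation of the α-acyloxy ester C3–H gives enolate 13, which adds in a 5-(enolexo)-exo-trig aldol to the C2 enone carbonyl four atoms away to form γ-lactone alkoxide 14 (bond C2–C3); 14 is a 3-oxido-1,5-diene (C8=C1–C2(O−)–C5–C6=C7) and undergoes an alkoxide-accelerated [3,3] shift in which C7–C8 forms and the ring bond C2–C5 breaks, so the five-membered lactone expands by four atoms to the nine-membered lactone enolate 15. The closest known reaction types are the ring-expanding anionic oxy-Cope rearrangement of 1,2-dialkenylcycloalkanolates and the intramolecular ester-enolate aldol; coupling them through an α-acyloxy ester enolate is without precedent, but the shift should be driven by the alkoxide-to-enolate change, by conjugation of the new C5=C6 bond with the lactone carbonyl and by relief of three contiguous fully substituted carbons. Ring closures: the γ-lactone closes 5-exo-trig and is only transient, and the nine-membered ring is not closed directly but arises by sigmatropic ring expansion. Stereocentres: C3 is set by the aldol face (without a chelating cation the larger prenyl group should lie syn to the oxide and the ester syn to the C2 dienyl group, and the aldol is reversible so only the aldolate that reaches the chair array reacts on), while C7 and C8 are set by a chair transition state of the trans-dialkenyl aldolate in which the 6E and 2E alkenes place the C7 side chain and the C8 homoprenyl group equatorial and the stereogenic C5 relays its configuration before it becomes trigonal. Selectivity needed: C3–H must be removed in preference to the γ-hydrogens of the enone (helped by the α-acyloxy group and one equivalent of base at −78 °C), the enolate must attack the ketone and not its own ester carbonyl (five- against three-membered transition state), and the concerted shift must outrun fragmentation of 14 to a C5 ester dienolate; the E geometry of the new C5=C6 bond forbids transannular attack of C1 on C9 in 15.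

**Step 7**
Reactants: 16 nine-membered keto lactone
Product: 17 methyl (2S,5S,6S)-5-methyl-2,6,8-tris(3-methylbut-2-en-1-yl)-5-(4-methylpent-3-en-1-yl)-3,9-dioxooxonane-2-carboxylate (both epimers at ring carbon 8 = C5)
Conditions: [(Ph3P)CuH]6 (0.4 equiv), t-BuOH (2 equiv), toluene, 0 → 25 °C; 1 M HCl work-up
Reagents that add atoms: none
Why: Conjugate reduction with the phosphine-stabilised monovalent copper hydride should be chemoselective for the strained E enoate over the hindered isolated C2 ketone and the esters; the configuration formed at C5 is irrelevant because C5 is enolised again in step 9.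

**Step 8**
Reactants: 17 saturated keto lactone; 18 1-benzoyl-1H-benzotriazole
Product: 19 methyl (2S,5R,6S)-4-benzoyl-5-methyl-2,6,8-tris(3-methylbut-2-en-1-yl)-5-(4-methylpent-3-en-1-yl)-3,9-dioxooxonane-2-carboxylate (epimers at ring carbons 4 and 8; partly enolised)
Conditions: MgBr2·OEt2 (2.5 equiv), i-Pr2NEt (3 equiv), CH2Cl2, 25 °C
Reagents that add atoms: 18 1-benzoyl-1H-benzotriazole, O=C(c1ccccc1)n1nnc2ccccc21
Why: Soft-enolisation C-acylation (magnesium chelation of the C2 ketone with the C4 ester, amine base) at C1, the only enolisable ketone α-position, gives the β-diketone; with the benzoyl group in place, C1 is a stabilised, non-nucleophilic diketonate in step 9 and cannot attack the lactone carbonyl C9.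

**Step 9**
Reactants: 19 benzoylated keto lactone
Product: 21 target CNP0269674.1, via dilithium dianion 20 (not isolated)
Conditions: LiN(i-Pr)2 (2.3 equiv), THF, −78 → −20 °C; 1 M HCl, −78 °C
Reagents that add atoms: none
Why: Transannular Lacey–Dieckmann condensation: the first equivalent of base masks C1/C2 as the diketonate, the second deprotonates C5 (the only remaining acidic C–H), and the lactone enolate closes onto the C4 methyl ester through the five-membered ring O1–C9–C5–C4–C3, which forms the furan-2,4-dione and with it the eight-membered carbocycle; the quaternary C5 can only form cis-bridged (5R) and C1 equilibrates through the enol to the 1R epimer.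

**Compound list**

1 | methyl (2S)-oxirane-2-carboxylate | COC(=O)[C@@H]1CO1 | starting material
2 | (2-methylprop-1-en-1-yl)magnesium bromide | CC(C)=C[Mg]Br | starting material
3 | methyl (2S)-2-hydroxy-5-methylhex-4-enoate | COC(=O)[C@@H](O)CC=C(C)C | intermediate
4 | (2E)-3,7-dimethylocta-2,6-dienoic acid (geranic acid) | CC(C)=CCC/C(C)=C/C(O)=O | starting material
5 | 2,2-dimethyl-1,3-dioxane-4,6-dione | CC1(C)OC(=O)CC(=O)O1 | starting material
6 | 5-[(2E)-1-hydroxy-3,7-dimethylocta-2,6-dien-1-ylidene]-2,2-dimethyl-1,3-dioxane-4,6-dione | CC(C)=CCC/C(C)=C/C(O)=C1C(=O)OC(C)(C)OC1=O | intermediate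
7 | (4E)-5,9-dimethyl-3-oxodeca-1,4,8-trien-1-one (acylketene) | CC(C)=CCC/C(C)=C/C(=O)C=C=O | intermediate
8 | methyl (2S)-2-{[(4E)-5,9-dimethyl-3-oxodeca-4,8-dienoyl]oxy}-5-methylhex-4-enoate | COC(=O)[C@H](CC=C(C)C)OC(=O)CC(=O)/C=C(\C)CCC=C(C)C | intermediate
9 | 5-methylhex-4-enal | CC(C)=CCCC=O | starting material
10 | methyl (2S)-2-{[(4E)-5,9-dimethyl-2-(5-methylhex-4-en-1-ylidene)-3-oxodeca-4,8-dienoyl]oxy}-5-methylhex-4-enoate (E/Z mixture at the new alkene) | COC(=O)[C@H](CC=C(C)C)OC(=O)C(=CCCC=C(C)C)C(=O)/C=C(\C)CCC=C(C)C | intermediate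
11 | 1-bromo-3-methylbut-2-ene (prenyl bromide) | CC(C)=CCBr | starting material
12 | methyl (2S)-2-{[(2R,4E)-5,9-dimethyl-2-(3-methylbut-2-en-1-yl)-2-[(1E)-5-methylhexa-1,4-dien-1-yl]-3-oxodeca-4,8-dienoyl]oxy}-5-methylhex-4-enoate | COC(=O)[C@H](CC=C(C)C)OC(=O)[C@](CC=C(C)C)(/C=C/CC=C(C)C)C(=O)/C=C(\C)CCC=C(C)C | intermediate
13 | potassium ester enolate of 12 (C3=C4 enolate, C5 R) | COC([O-])=C(CC=C(C)C)OC(=O)[C@](CC=C(C)C)(/C=C/CC=C(C)C)C(=O)/C=C(\C)CCC=C(C)C.[K+] | intermediate
14 | potassium (2S,3S,4R)-3-[(1E)-2,6-dimethylhepta-1,5-dien-1-yl]-2-(methoxycarbonyl)-2,4-bis(3-methylbut-2-en-1-yl)-4-[(1E)-5-methylhexa-1,4-dien-1-yl]-5-oxooxolan-3-olate (aldolate; C3 S, C2 S, C5 R) | O=C1O[C@](CC=C(C)C)(C(=O)OC)[C@]([O-])(/C=C(\C)CCC=C(C)C)[C@@]1(CC=C(C)C)/C=C/CC=C(C)C.[K+] | intermediate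
15 | potassium C1=C2 enolate of 16 | CC(C)=CCC[C@]1(C)[C@@H](CC=C(C)C)/C=C(\CC=C(C)C)C(=O)O[C@@](CC=C(C)C)(C([O-])=C1)C(=O)OC.[K+] | intermediate
16 | methyl (2S,5S,6S,7E)-5-methyl-2,6,8-tris(3-methylbut-2-en-1-yl)-5-(4-methylpent-3-en-1-yl)-3,9-dioxo-2,3,4,5,6,9-hexahydrooxonine-2-carboxylate (C3 S, C7 S, C8 as in the target) | CC(C)=CCC[C@]1(C)[C@@H](CC=C(C)C)/C=C(\CC=C(C)C)C(=O)O[C@@](CC=C(C)C)(C(=O)C1)C(=O)OC | intermediate
17 | methyl (2S,5S,6S)-5-methyl-2,6,8-tris(3-methylbut-2-en-1-yl)-5-(4-methylpent-3-en-1-yl)-3,9-dioxooxonane-2-carboxylate (C5 epimers) | CC(C)=CCC[C@]1(C)[C@@H](CC=C(C)C)CC(CC=C(C)C)C(=O)O[C@@](CC=C(C)C)(C(=O)C1)C(=O)OC | intermediate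
18 | 1-benzoyl-1H-benzotriazole | O=C(c1ccccc1)n1nnc2ccccc21 | starting material
19 | methyl (2S,5R,6S)-4-benzoyl-5-methyl-2,6,8-tris(3-methylbut-2-en-1-yl)-5-(4-methylpent-3-en-1-yl)-3,9-dioxooxonane-2-carboxylate (C1 and C5 epimers) | CC(C)=CCC[C@]1(C)[C@@H](CC=C(C)C)CC(CC=C(C)C)C(=O)O[C@@](CC=C(C)C)(C(=O)C1C(=O)c1ccccc1)C(=O)OC | intermediate
20 | dilithium dianion of 19 (C1/C2 diketonate and C5 lactone enolate) | CC(C)=CCC[C@]1(C)[C@@H](CC=C(C)C)CC(CC=C(C)C)=C([O-])O[C@@](CC=C(C)C)(C([O-])=C1C(=O)c1ccccc1)C(=O)OC.[Li+].[Li+] | intermediate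
21 | target CNP0269674.1 (1R,3S,5R,7S,8R in the numbering above: benzoyl on C1, ketones C2 and C4, prenyl on C3, C5 and C7, methyl and 4-methylpent-3-enyl on C8, lactone O1–C9(=O) bridging C3 and C5) | CC(C)=CCC[C@]1(C)[C@@H](CC=C(C)C)C[C@@]2(CC=C(C)C)C(=O)O[C@@](CC=C(C)C)(C(=O)[C@H]1C(=O)c1ccccc1)C2=O | target

**Step count and risks**

Total steps: 9. Longest linear sequence: 8 steps (steps 2–9 from geranic acid; equally steps 1 and 3–9 from the glycidate).

Steps most likely to fail:

1. Step 6 (proposed new method). What may go wrong: the alkoxide 14 fragments in the C2–C5 sense to an ester dienolate that recombines without relay of configuration or closes a furandione by five-membered Claisen condensation; the shift runs through the boat array of the cis-dialkenyl aldolate and inverts the C7/C8 relationship; or the base removes a γ-hydrogen of the enone and scrambles the 2E geometry. Fallback with known chemistry, from 12 back to 16: aldol and rearrangement are run as two separate operations. LiN(SiMe3)2 in THF at −78 °C followed by protonation gives the hydroxy lactone F1, since lithium aldolates do not undergo the shift at this temperature. The diastereomer with trans alkenyl groups and prenyl syn to hydroxyl is selected by chromatography and submitted to the classical ring-expanding anionic oxy-Cope rearrangement (KH, 18-crown-6, THF, 0 °C), which returns to 16.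

2. Step 5. What may go wrong: low facial selectivity at the extended enolate, competing O- or γ-alkylation, or ring closure of the enolate onto the C4 methyl ester. Fallback, from 8 back to 12: the quaternary centre is built by aldol addition instead of alkylation. C-Prenylation of 8 (K2CO3, 11, acetone) gives the α-prenyl β-keto ester F2. Aldol addition to aldehyde 9 (TiCl4, Et3N, CH2Cl2, −78 °C) gives the β-hydroxy compound F3 with the quaternary C5; its C5 epimers are diastereomers and are separated at this stage. Mesylation and elimination away from the quaternary carbon (MsCl, Et3N; then DBU) gives the E alkene and returns to 12.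

3. Step 9. What may go wrong: slow deprotonation of the hindered lactone α-C–H, and reopening of the non-enolisable β-keto lactone by the methoxide released (retro-Claisen). Fallback, from 16 back to 21: 16 is benzoylated directly under the conditions of step 8 to give the unsaturated diketone F4. Treatment with KN(SiMe3)2 (1 equiv) and then LiBH(s-Bu)3 at −78 °C delivers hydride to C6, so the C5 enolate forms regiospecifically without strong base and closes onto the C4 ester (reductive Dieckmann), with the trialkylborane binding the methoxide; acid work-up gives 21.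

**Further compounds**

F1 | step 6 | methyl (2S,3S,4R)-3-[(1E)-2,6-dimethylhepta-1,5-dien-1-yl]-3-hydroxy-2,4-bis(3-methylbut-2-en-1-yl)-4-[(1E)-5-methylhexa-1,4-dien-1-yl]-5-oxooxolane-2-carboxylate | O=C1O[C@](CC=C(C)C)(C(=O)OC)[C@](O)(/C=C(\C)CCC=C(C)C)[C@@]1(CC=C(C)C)/C=C/CC=C(C)C
F2 | step 5 | methyl (2S)-2-{[(4E)-5,9-dimethyl-2-(3-methylbut-2-en-1-yl)-3-oxodeca-4,8-dienoyl]oxy}-5-methylhex-4-enoate | COC(=O)[C@H](CC=C(C)C)OC(=O)C(CC=C(C)C)C(=O)/C=C(\C)CCC=C(C)C
F3 | step 5 | methyl (2S)-2-{[(2R,4E)-2-(1-hydroxy-5-methylhex-4-en-1-yl)-5,9-dimethyl-2-(3-methylbut-2-en-1-yl)-3-oxodeca-4,8-dienoyl]oxy}-5-methylhex-4-enoate | COC(=O)[C@H](CC=C(C)C)OC(=O)[C@](CC=C(C)C)(C(O)CCC=C(C)C)C(=O)/C=C(\C)CCC=C(C)C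
F4 | step 9 | methyl (2S,5R,6S,7E)-4-benzoyl-5-methyl-2,6,8-tris(3-methylbut-2-en-1-yl)-5-(4-methylpent-3-en-1-yl)-3,9-dioxo-2,3,4,5,6,9-hexahydrooxonine-2-carboxylate | CC(C)=CCC[C@]1(C)[C@@H](CC=C(C)C)/C=C(\CC=C(C)C)C(=O)O[C@@](CC=C(C)C)(C(=O)C1C(=O)c1ccccc1)C(=O)OC
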